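## Retrosynthetic overview
1. Ring C is opened at the O1–C2 bond: (2S)-flavanone ⇒ (E)-2'-hydroxychalcone. In the forward direction, a catalytic enantioselective intramolecular oxa-Michael addition closes ring C, forms the C–O bond and sets C2 in the last step.
2. Chalcone ⇒ 3-prenyl-2,4-dihydroxyacetophenone + 2,2-dimethyl-8-prenylchromene-6-carbaldehyde (Claisen–Schmidt condensation, no protecting groups).
3. Chromene aldehyde ⇒ 3,5-diprenyl-4-hydroxybenzaldehyde (DDQ dehydrogenative O–C ring closure; there is one OH, so only one pyran can form) ⇒ 4-hydroxybenzaldehyde + 2 prenyl bromide.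
4. Prenyl ketone ⇒ 2,4-dihydroxyacetophenone + prenyl bromide (phenoxide C-alkylation at C3).
5. Ring order: benzene rings A and B are bought, the pyran of the chromene is formed first (step 2), and ring C is formed last (step 5).

**Assumption:** the facial sense of a reaction that has never been run cannot be guaranteed. The tert-leucine-derived catalyst is defined as the enantiomer that gives (2S)-11; the product is checked by CD ((2S)-flavanones show a positive band near 330 nm and a negative band near 290–310 nm).

**Catalyst of step 5 (cat-A):**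
- Name: 1-[3,5-bis(trifluoromethyl)phenyl]-3-[3,3-dimethyl-1-{[tris(4-methoxyphenyl)-λ5-phosphanylidene]amino}butan-2-yl]thiourea, C36H38F6N3O3PS.
- SMILES (stereochemistry not shown): CC(C)(C)C(NC(=S)Nc1cc(C(F)(F)F)cc(C(F)(F)F)c1)CN=P(c1ccc(OC)cc1)(c1ccc(OC)cc1)c1ccc(OC)cc1
- It belongs to a known family of bifunctional iminophosphorane catalysts and is prepared beforehand from tert-leucine. It is used in catalytic amount and is not counted as a route step.

## Route

**Step 1**
Reactants: 1 4-hydroxybenzaldehyde; 2 prenyl bromide (1-bromo-3-methylbut-2-ene)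
Product: 4 4-hydroxy-3,5-bis(3-methylbut-2-en-1-yl)benzaldehyde, via monoprenyl aldehyde 3 (not isolated)
Conditions: 2 (2.5 equiv), KOH (2.5 equiv), H2O, 0 °C to rt, 36 h
Reagents that add atoms: prenyl bromide (2), CC(C)=CCBr
Why: Phenoxide ortho C-alkylation (SN2) in water, where hydrogen bonding to the phenoxide oxygen steers the allylic bromide to the two free ortho carbons (para is blocked by CHO) and each alkylation is followed by rearomatisation; this is precedented on this aldehyde in modest yield (expect 25–35%) and forms no stereocenter.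

**Step 2**
Reactants: 4 4-hydroxy-3,5-bis(3-methylbut-2-en-1-yl)benzaldehyde
Product: 6 2,2-dimethyl-8-(3-methylbut-2-en-1-yl)-2H-chromene-6-carbaldehyde, via o-quinone methide 5 (not isolated)
Conditions: DDQ (1.1 equiv), 1,4-dioxane, reflux, 3 h
Reagents that add atoms: none
Why: DDQ cyclodehydrogenation of an ortho-prenylphenol, in which hydride abstraction from the benzylic/allylic CH2 gives o-quinone methide 5 and this closes by oxa-6π electrocyclisation; the single OH means only one of the two equivalent prenyl groups can be consumed, so the other survives.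

**Step 3**
Reactants: 7 2,4-dihydroxyacetophenone; 2 prenyl bromide
Product: 8 1-[2,4-dihydroxy-3-(3-methylbut-2-en-1-yl)phenyl]ethan-1-one
Conditions: 2 (1.1 equiv), KOH (1.1 equiv), H2O, 0 °C to rt, 24 h
Reagents that add atoms: prenyl bromide (2), CC(C)=CCBr
Why: Phenoxide C-alkylation, in which the 4-phenoxide (the 2-OH stays locked in a hydrogen bond to the acetyl group) reacts mainly at C3, the ortho carbon activated by both oxygens; this is a known preparation (expect 30–40% after removal of the 5-prenyl and 4-O-prenyl isomers) and forms no stereocenter.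

**Step 4**
Reactants: 8 1-[2,4-dihydroxy-3-(3-methylbut-2-en-1-yl)phenyl]ethan-1-one; 6 2,2-dimethyl-8-(3-methylbut-2-en-1-yl)-2H-chromene-6-carbaldehyde
Product: 10 (E)-1-[2,4-dihydroxy-3-(3-methylbut-2-en-1-yl)phenyl]-3-[2,2-dimethyl-8-(3-methylbut-2-en-1-yl)-2H-chromen-6-yl]prop-2-en-1-one, via aldol adduct 9 (not isolated)
Conditions: KOH (12 equiv, 50% aq), EtOH, rt, 48 h; then 1 M HCl, 0 °C, to pH 5
Reagents that add atoms: none
Why: Claisen–Schmidt condensation (aldol addition, then E1cB dehydration that erases the transient carbinol centre of 9) gives the thermodynamic E-enone; the aldehyde has no free OH, the strongly basic medium keeps the product open as its phenoxide so no racemic flavanone forms, and the prenyl and chromene groups are inert to base.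

**Step 5**
Reactants: 10 (E)-chalcone
Product: 11 (2S)-7-hydroxy-8-(3-methylbut-2-en-1-yl)-2-[2,2-dimethyl-8-(3-methylbut-2-en-1-yl)-2H-chromen-6-yl]-2,3-dihydro-4H-chromen-4-one
Conditions: cat-A [1-[3,5-bis(trifluoromethyl)phenyl]-3-[3,3-dimethyl-1-{[tris(4-methoxyphenyl)-λ5-phosphanylidene]amino}butan-2-yl]thiourea, C36H38F6N3O3PS] (10 mol%, antipode giving the (2S)-flavanone), dry toluene (0.1 M), N2, 0 °C to rt, 24–72 h (chiral HPLC control, stop near 85% conversion); filtration through silica gel, recovered 10 recycled
Reagents that add atoms: none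
Why: Proposed new method: an enantioselective 6-endo-trig intramolecular oxa-Michael addition of a plain, not ester-activated 2'-hydroxychalcone with a free 4'-OH under bifunctional iminophosphorane/thiourea catalysis; the superbase deprotonates the substrate to a tight chiral ion pair (resting state 4'-phenoxide, in fast proton exchange with the reactive 2'-phenoxide, so the acidic phenols of substrate and product only buffer the catalyst and do not shift the equilibrium); the thiourea N–H pair takes the carbonyl oxygen away from the intramolecular 2'-OH···O=C hydrogen bond so that the aryl–carbonyl bond can rotate into the productive rotamer; the ion-paired 2'-oxygen adds to the Si face of C-β to give (2S), and the iminophosphoranium N–H protonates C3; because the reaction is reversible it is run cold (which favours the closed form) and stopped before equilibrium, where the minor enantiomer can arise only through the slow mismatched closure; the closest known reaction types are the cinchona thiourea/tertiary amine cyclisation of 2'-hydroxychalcones (high ee only with ester-activated substrates) and the iminophosphorane-catalysed oxa-Michael cyclisation of alcohols onto unsaturated esters and amides.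

## Compound list
1 | 4-hydroxybenzaldehyde | O=Cc1ccc(O)cc1 | starting material
2 | prenyl bromide (1-bromo-3-methylbut-2-ene) | CC(C)=CCBr | starting material
3 | 4-hydroxy-3-(3-methylbut-2-en-1-yl)benzaldehyde (not isolated) | CC(C)=CCc1cc(C=O)ccc1O | intermediate
4 | 4-hydroxy-3,5-bis(3-methylbut-2-en-1-yl)benzaldehyde | CC(C)=CCc1cc(C=O)cc(CC=C(C)C)c1O | intermediate
5 | (3Z)-5-(3-methylbut-2-en-1-yl)-3-(3-methylbut-2-en-1-ylidene)-4-oxocyclohexa-1,5-diene-1-carbaldehyde, o-quinone methide (not isolated) | O=C1/C(=C\C=C(C)C)C=C(C=O)C=C1CC=C(C)C | intermediate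
6 | 2,2-dimethyl-8-(3-methylbut-2-en-1-yl)-2H-chromene-6-carbaldehyde | CC(C)=CCc1cc(C=O)cc2c1OC(C)(C)C=C2 | intermediate
7 | 2,4-dihydroxyacetophenone | CC(=O)c1ccc(O)cc1O | starting material
8 | 1-[2,4-dihydroxy-3-(3-methylbut-2-en-1-yl)phenyl]ethan-1-one | CC(=O)c1ccc(O)c(CC=C(C)C)c1O | intermediate
9 | racemic 1-[2,4-dihydroxy-3-(3-methylbut-2-en-1-yl)phenyl]-3-hydroxy-3-[2,2-dimethyl-8-(3-methylbut-2-en-1-yl)-2H-chromen-6-yl]propan-1-one, aldol adduct (not isolated) | CC(C)=CCc1cc(C(O)CC(=O)c2ccc(O)c(CC=C(C)C)c2O)cc2c1OC(C)(C)C=C2 | intermediate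
10 | (E)-1-[2,4-dihydroxy-3-(3-methylbut-2-en-1-yl)phenyl]-3-[2,2-dimethyl-8-(3-methylbut-2-en-1-yl)-2H-chromen-6-yl]prop-2-en-1-one | CC(C)=CCc1cc(/C=C/C(=O)c2ccc(O)c(CC=C(C)C)c2O)cc2c1OC(C)(C)C=C2 | intermediate
11 | (2S)-7-hydroxy-8-(3-methylbut-2-en-1-yl)-2-[2,2-dimethyl-8-(3-methylbut-2-en-1-yl)-2H-chromen-6-yl]-2,3-dihydro-4H-chromen-4-one | CC(C)=CCc1cc([C@@H]2CC(=O)c3ccc(O)c(CC=C(C)C)c3O2)cc2c1OC(C)(C)C=C2 | target

## Step count
- Total steps: 5.
- Longest linear sequence: 4 (steps 1, 2, 4, 5; step 3 is the one-step side branch).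

## Three steps most likely to fail

**Step 5 (the proposed new reaction).**
- Risks: the acidic 4'-OH and 7-OH may park the catalyst as an unreactive phenoxide. Reversibility may erode the ee. The level of induction is unknown.
- Fallback (known chemistry; resolution replaces asymmetric catalysis): it sets out from 10. Heating 10 with NaOAc in refluxing EtOH is the standard chalcone–flavanone isomerisation. It gives the racemic flavanone F1, from which unreacted 10 is separated. Preparative HPLC on an amylose tris(3,5-dimethylphenylcarbamate) phase separates F1 into 11 and the (2R)-flavanone F2. F2 is returned to the NaOAc treatment, which re-equilibrates it through 10 back to F1 for another pass. The fallback comes back to the route at 11.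

**Step 1.**
- Risks: the double ortho C-prenylation of an electron-poor phenoxide competes with O-alkylation and with hydrolysis of 2, and it may stall at 3.
- Fallback: this gives up phenoxide C-alkylation, and the DDQ step with it. The pyran is built first and the prenyl group is attached last by cross-coupling. It sets out from 1. Monobromination (Br2, CHCl3, 0 °C) gives 3-bromo-4-hydroxybenzaldehyde F3. O-alkylation with 3-chloro-3-methylbut-1-yne (K2CO3, KI, acetone, reflux) gives 3-bromo-4-[(2-methylbut-3-yn-2-yl)oxy]benzaldehyde F4. Heating F4 in N,N-diethylaniline at 190 °C triggers a propargyl Claisen rearrangement to the only free ortho carbon, then a 1,5-H shift and an oxa-6π closure, giving 8-bromo-2,2-dimethyl-2H-chromene-6-carbaldehyde F5. Stille coupling with tributyl(3-methylbut-2-en-1-yl)stannane (Pd(PPh3)4, DMF, 100 °C) installs the linear prenyl group. The fallback comes back to the route at 6.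

**Step 3.**
- Risks: C3, C5 and O alkylation compete, and the isolated yield of 8 may be too low.
- Fallback: the direct C–C alkylation is replaced by selective O-alkylation and a sigmatropic transfer. It sets out from 7. The free 4-OH (the 2-OH is hydrogen-bonded and inert) is alkylated with 3-chloro-3-methylbut-1-yne (K2CO3, KI, acetone, reflux) to give 1-{2-hydroxy-4-[(2-methylbut-3-yn-2-yl)oxy]phenyl}ethan-1-one F6. Semihydrogenation (H2, Pd/CaCO3 poisoned with Pb(OAc)2, quinoline, EtOAc, rt) gives 1-{2-hydroxy-4-[(2-methylbut-3-en-2-yl)oxy]phenyl}ethan-1-one F7. Aromatic Claisen rearrangement (N,N-diethylaniline, 130 °C) delivers the inverted allyl unit, which is the linear prenyl group, preferentially to C3. The fallback comes back to the route at 8.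

## Further compounds
F1 | step 5 | racemic 7-hydroxy-8-(3-methylbut-2-en-1-yl)-2-[2,2-dimethyl-8-(3-methylbut-2-en-1-yl)-2H-chromen-6-yl]-2,3-dihydro-4H-chromen-4-one | CC(C)=CCc1cc(C2CC(=O)c3ccc(O)c(CC=C(C)C)c3O2)cc2c1OC(C)(C)C=C2
F2 | step 5 | (2R)-7-hydroxy-8-(3-methylbut-2-en-1-yl)-2-[2,2-dimethyl-8-(3-methylbut-2-en-1-yl)-2H-chromen-6-yl]-2,3-dihydro-4H-chromen-4-one | CC(C)=CCc1cc([C@H]2CC(=O)c3ccc(O)c(CC=C(C)C)c3O2)cc2c1OC(C)(C)C=C2
F3 | step 1 | 3-bromo-4-hydroxybenzaldehyde | O=Cc1ccc(O)c(Br)c1
F4 | step 1 | 3-bromo-4-[(2-methylbut-3-yn-2-yl)oxy]benzaldehyde | C#CC(C)(C)Oc1ccc(C=O)cc1Br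
F5 | step 1 | 8-bromo-2,2-dimethyl-2H-chromene-6-carbaldehyde | CC1(C)C=Cc2cc(C=O)cc(Br)c2O1
F6 | step 3 | 1-{2-hydroxy-4-[(2-methylbut-3-yn-2-yl)oxy]phenyl}ethan-1-one | CC(=O)c1ccc(OC(C)(C)C#C)cc1O
F7 | step 3 | 1-{2-hydroxy-4-[(2-methylbut-3-en-2-yl)oxy]phenyl}ethan-1-one | CC(=O)c1ccc(OC(C)(C)C=C)cc1O
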